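Ring B (C6–C11), with oxidised C9 para to the quaternary spiro carbon C6, is a dearomatised para-alkylphenol, so the route rests on disconnecting C5–C6 of ring A. A phenol carrying a para tether (benzylic gem-dimethyl carbon, silyl-protected C3 carbinol, terminal alkyne) is cyclised by cationic gold: the carbon para to the hydroxyl adds to the internal alkyne carbon. In one operation this forms C5–C6, closes ring A, installs the C5 methylene and turns the arene into a symmetric spirodienone. The C3 stereocentre, from an asymmetric propargylation, later directs the C5 epoxidation and is finally inverted to the bromide; a chiral copper hydride differentiates the dienone arms to fix C6.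

Key step: step 7

Remark on locants: spiro compounds are numbered C1 (CMe2), C2, C3, C4, C5, C6 (spiro) in ring A, C7–C11 in ring B and C12 for the exocyclic carbon on C9; open-chain compounds carry chain locants (chain C4 becomes C3). The descriptor at this carbon changes from R (10–12) to S (13–19) only because the CIP ranking of its two methylene branches changes on ring closure.

Assumption: the arm selected in step 8 depends on the ligand antipode, which cannot be predicted with certainty for this substrate; whichever enantiomer of DTBM-SEGPHOS [5,5′-bis[bis(3,5-di-tert-butyl-4-methoxyphenyl)phosphino]-4,4′-bi-1,3-benzodioxole] leads to reduction of the required arm in a trial run is to be used.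

Step 1
Reactants: 1 anisole; 2 3-methylbut-2-enoic acid
Product: 3 3-(4-methoxyphenyl)-3-methylbutanoic acid
Conditions: AlCl3 (2.5 equiv), anisole (3 equiv), CH2Cl2, 0 °C → rt
Reagents that add atoms: none
Why: Friedel–Crafts alkylation in which the Lewis acid turns the unsaturated acid into a tertiary cation equivalent that attacks anisole para to the methoxy group, building the benzylic quaternary carbon (later C1) in one operation.

Step 2
Reactants: 3 3-(4-methoxyphenyl)-3-methylbutanoic acid
Product: 5 methyl 3-(4-hydroxyphenyl)-3-methylbutanoate, via 3-(4-hydroxyphenyl)-3-methylbutanoic acid 4 (not isolated)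
Conditions: BBr3 (3 equiv), CH2Cl2, −78 → 0 °C; then MeOH, 60 °C
Reagents that add atoms: methanol, CO
Why: BBr3 cleavage of the aryl methyl ether followed by Fischer esterification with the HBr–methanol formed on quenching, placed here so that the only harsh deprotection of the route is over before any alkyne or silyl ether exists.

Step 3
Reactants: 5 methyl 3-(4-hydroxyphenyl)-3-methylbutanoate
Product: 6 methyl 3-[4-(tert-butyldimethylsilyloxy)phenyl]-3-methylbutanoate
Conditions: TBSCl (1.2 equiv), imidazole (2.5 equiv), DMF, rt
Reagents that add atoms: tert-butyldimethylsilyl chloride, CC(C)(C)[Si](C)(C)Cl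
Why: Standard silylation of a phenol, giving an aryl silyl ether that tolerates hydride and boronate chemistry and can later be removed by carbonate in methanol without touching an alkyl silyl ether or an alkyne.

Step 4
Reactants: 6 methyl 3-[4-(tert-butyldimethylsilyloxy)phenyl]-3-methylbutanoate
Product: 7 3-[4-(tert-butyldimethylsilyloxy)phenyl]-3-methylbutanal
Conditions: i-Bu2AlH (1.1 equiv), CH2Cl2, −78 °C; MeOH, then aq. potassium sodium tartrate
Reagents that add atoms: none
Why: Partial reduction of a methyl ester to the aldehyde with one equivalent of i-Bu2AlH at low temperature, a standard transformation that leaves the aryl silyl ether intact.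

Step 5
Reactants: 7 3-[4-(tert-butyldimethylsilyloxy)phenyl]-3-methylbutanal; 8 allenylboronic acid pinacol ester
Product: 10 (4R)-2-[4-(tert-butyldimethylsilyloxy)phenyl]-2-methylhept-6-yn-4-ol, via homopropargylic pinacol borate 9 (not isolated)
Conditions: 8 (1.5 equiv), (R)-TRIP [(R)-3,3′-bis(2,4,6-triisopropylphenyl)-1,1′-binaphthyl-2,2′-diyl hydrogen phosphate] (10 mol %), 4 Å MS, toluene, 0 °C; aq. NaHCO3
Reagents that add atoms: none
Why: Chiral phosphoric acid-catalysed propargylation of an aldehyde by an allenylboronate through a closed six-membered SE2′ transition state; by analogy with other aldehydes the R acid should direct the propargyl group to the Re face and set the carbinol carbon (later C3) as R.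

Step 6
Reactants: 10 (4R)-2-[4-(tert-butyldimethylsilyloxy)phenyl]-2-methylhept-6-yn-4-ol
Product: 12 4-[(4R)-4-(tert-butyldimethylsilyloxy)-2-methylhept-6-yn-2-yl]phenol, via bis-silyl ether 11 (not isolated)
Conditions: TBSCl (1.5 equiv), imidazole (3 equiv), DMF, rt; aqueous work-up; then K2CO3 (0.3 equiv), MeOH, rt
Reagents that add atoms: tert-butyldimethylsilyl chloride, CC(C)(C)[Si](C)(C)Cl
Why: Silylation of the secondary alcohol followed by chemoselective base-mediated methanolysis of the aryl silyl ether (phenoxide is the far better leaving group), which frees the phenol under conditions harmless to the alkyl silyl ether and the terminal alkyne.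

Step 7
Reactants: 12 4-[(4R)-4-(tert-butyldimethylsilyloxy)-2-methylhept-6-yn-2-yl]phenol
Product: 13 (3S)-3-(tert-butyldimethylsilyloxy)-1,1-dimethyl-5-methylidenespiro[5.5]undeca-7,10-dien-9-one
Conditions: Ph3PAuNTf2 (5 mol %), 4 Å MS, dry CH2Cl2, 0 °C → rt
Reagents that add atoms: none
Why: Cationic monovalent gold binds the terminal alkyne, the arene carbon para to the hydroxyl (future C6) adds anti to gold at the internal alkyne carbon (future C5), the alkenyl-gold oxocarbenium ion loses the phenolic proton to give the dienone, and protodeauration leaves the C5 methylene. The closest known reaction type is the gold-catalysed intramolecular ipso-Friedel–Crafts alkenylation of para-tethered phenols to spirocyclohexadienones, which is established for five-membered closures and is applied here to a tether one carbon longer. Ring A is closed in the 6-exo-dig mode. No stereocentre is created, because the two arms of ring B are identical, and C3 is untouched. The step needs ipso instead of ortho attack and carbon instead of oxygen attack: the para carbon is the most nucleophilic site of the phenol and its attack becomes irreversible once the O–H proton is lost, ortho attack would demand a seven-membered ring, the benzylic gem-dimethyl group folds the tether (gem-dialkyl effect), Markovnikov polarisation sends the nucleophile to the internal carbon, and the C3 oxygen is capped as a silyl ether so that it cannot add to the alkyne. The exothermic change of an alkyne into an alkene offsets the aromatic stabilisation that is given up.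

Step 8
Reactants: 13 (3S)-3-(tert-butyldimethylsilyloxy)-1,1-dimethyl-5-methylidenespiro[5.5]undeca-7,10-dien-9-one
Product: 15 (3S,6S)-3-(tert-butyldimethylsilyloxy)-1,1-dimethyl-5-methylidenespiro[5.5]undec-7-en-9-one, via silyl dienol ether 14 (not isolated)
Conditions: Cu(OAc)2 (5 mol %), DTBM-SEGPHOS (5.5 mol %, the antipode that gives the 6S enone), (EtO)2MeSiH (1.3 equiv), toluene, −20 °C; then 1 M HCl, THF, 0 °C
Reagents that add atoms: none
Why: Copper hydride conjugate reduction used as a desymmetrisation of a 4,4-disubstituted cyclohexadienone: the ligand-bound monovalent copper hydride delivers hydride to C11 from the ring B face on the side of the flat C5 methylene, away from the C1 gem-dimethyl group, the ligand antipode decides which diastereotopic arm presents that face and so sets C6 as S, and silyl transfer to the enolate gives 14, which shields the second arm from reduction until acidic work-up.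

Step 9
Reactants: 15 (3S,6S)-3-(tert-butyldimethylsilyloxy)-1,1-dimethyl-5-methylidenespiro[5.5]undec-7-en-9-one
Product: 16 (3S,6S,9E)-9-(bromomethylidene)-3-(tert-butyldimethylsilyloxy)-1,1-dimethyl-5-methylidenespiro[5.5]undec-7-ene
Conditions: Ph3P+CH2Br Br− (3 equiv), KOt-Bu (2.9 equiv), THF, −78 °C; add 15, −78 °C → rt; chromatographic removal of any Z isomer
Reagents that add atoms: (bromomethyl)triphenylphosphonium bromide, BrC[P+](c1ccccc1)(c1ccccc1)c1ccccc1.[Br-]
Why: Wittig bromomethylenation of the enone carbonyl by 1,2-addition, in which the halo-ylide is expected to place bromine cis to the bulkier sp3 flank (C10H2) and trans to the vinylic C8, as in Z-selective Wittig reactions of such ylides, which corresponds to the required E geometry.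

Step 10
Reactants: 16 (3S,6S,9E)-9-(bromomethylidene)-3-(tert-butyldimethylsilyloxy)-1,1-dimethyl-5-methylidenespiro[5.5]undec-7-ene
Product: 17 (3S,6S,9E)-9-(bromomethylidene)-1,1-dimethyl-5-methylidenespiro[5.5]undec-7-en-3-ol
Conditions: Bu4NF (1.5 equiv), THF, 0 °C → rt; H2O
Reagents that add atoms: none
Why: Fluoride cleavage of the alkyl silyl ether, to which the bromodiene and the exocyclic alkene are inert, releases the C3 hydroxyl needed as a directing group.

Step 11
Reactants: 17 (3S,6S,9E)-9-(bromomethylidene)-1,1-dimethyl-5-methylidenespiro[5.5]undec-7-en-3-ol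
Product: 18 (3S,5S,6S,9E)-9-(bromomethylidene)-1,1-dimethylspiro[5.5]undec-7-en-3-ol carrying a spiro-oxirane at C5 (oxirane oxygen on C5 cis to the C3 hydroxyl)
Conditions: VO(acac)2 (5 mol %), t-BuOOH (1.5 equiv), CH2Cl2, 0 °C → rt
Reagents that add atoms: tert-butyl hydroperoxide, CC(C)(C)OO
Why: Hydroxyl-directed epoxidation of a homoallylic alcohol in which the vanadium alkoxide of the axial C3 oxygen delivers the peroxide oxygen to the same face of the C5 methylene (C5 becomes S), while the bromodiene has no nearby hydroxyl and should not react.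

Step 12
Reactants: 18 spiro-oxirane of step 11
Product: 19 (3S,5S,6S,9E)-9-(bromomethylidene)-1,1,5-trimethylspiro[5.5]undec-7-ene-3,5-diol
Conditions: LiBHEt3 (3 equiv), THF, 0 °C → rt; H2O
Reagents that add atoms: none
Why: SN2 hydride opening of a 1,1-disubstituted epoxide at its methylene carbon by LiBHEt3 turns the oxirane into the C5 methyl carbinol without breaking any bond to C5, so its configuration is kept, and alkenyl bromides are inert to this reagent at these temperatures.

Step 13
Reactants: 19 (3S,5S,6S,9E)-9-(bromomethylidene)-1,1,5-trimethylspiro[5.5]undec-7-ene-3,5-diol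
Product: 20 (3R,5S,6S,9E)-3-bromo-9-(bromomethylidene)-1,1,5-trimethylspiro[5.5]undec-7-en-5-ol
Conditions: CBr4 (1.5 equiv), PPh3 (1.6 equiv), 2,6-lutidine, CH2Cl2, 0 °C → rt
Reagents that add atoms: tetrabromomethane, BrC(Br)(Br)Br
Why: Appel bromination in which the secondary C3 hydroxyl becomes an oxyphosphonium leaving group that bromide displaces by SN2 with inversion (3S alcohol to 3R bromide), the chair with this group axial letting bromide enter equatorially, while the hindered tertiary C5 hydroxyl should stay unactivated.

Compound list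
1 | anisole | COc1ccccc1 | starting material
2 | 3-methylbut-2-enoic acid | CC(C)=CC(=O)O | starting material
3 | 3-(4-methoxyphenyl)-3-methylbutanoic acid | COc1ccc(cc1)C(C)(C)CC(=O)O | intermediate
4 | 3-(4-hydroxyphenyl)-3-methylbutanoic acid (formed in the flask) | CC(C)(CC(=O)O)c1ccc(O)cc1 | intermediate
5 | methyl 3-(4-hydroxyphenyl)-3-methylbutanoate | COC(=O)CC(C)(C)c1ccc(O)cc1 | intermediate
6 | methyl 3-[4-(tert-butyldimethylsilyloxy)phenyl]-3-methylbutanoate | COC(=O)CC(C)(C)c1ccc(O[Si](C)(C)C(C)(C)C)cc1 | intermediate
7 | 3-[4-(tert-butyldimethylsilyloxy)phenyl]-3-methylbutanal | O=CCC(C)(C)c1ccc(O[Si](C)(C)C(C)(C)C)cc1 | intermediate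
8 | allenylboronic acid pinacol ester | C=C=CB1OC(C)(C)C(C)(C)O1 | starting material
9 | pinacol borate of (4R)-2-[4-(tert-butyldimethylsilyloxy)phenyl]-2-methylhept-6-yn-4-ol (formed in the flask) | CC(C)(C[C@H](OB1OC(C)(C)C(C)(C)O1)CC#C)c1ccc(O[Si](C)(C)C(C)(C)C)cc1 | intermediate
10 | (4R)-2-[4-(tert-butyldimethylsilyloxy)phenyl]-2-methylhept-6-yn-4-ol | CC(C)(C[C@H](O)CC#C)c1ccc(O[Si](C)(C)C(C)(C)C)cc1 | intermediate
11 | tert-butyl{4-[(4R)-4-(tert-butyldimethylsilyloxy)-2-methylhept-6-yn-2-yl]phenoxy}dimethylsilane (formed in the flask) | CC(C)(C[C@H](O[Si](C)(C)C(C)(C)C)CC#C)c1ccc(O[Si](C)(C)C(C)(C)C)cc1 | intermediate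
12 | 4-[(4R)-4-(tert-butyldimethylsilyloxy)-2-methylhept-6-yn-2-yl]phenol | CC(C)(C[C@H](O[Si](C)(C)C(C)(C)C)CC#C)c1ccc(O)cc1 | intermediate
13 | (3S)-3-(tert-butyldimethylsilyloxy)-1,1-dimethyl-5-methylidenespiro[5.5]undeca-7,10-dien-9-one | CC1(C)C[C@H](O[Si](C)(C)C(C)(C)C)CC(=C)C12C=CC(=O)C=C2 | intermediate
14 | (3S,6S)-3-(tert-butyldimethylsilyloxy)-9-[diethoxy(methyl)silyloxy]-1,1-dimethyl-5-methylidenespiro[5.5]undeca-7,9-diene (formed in the flask) | CC1(C)C[C@H](O[Si](C)(C)C(C)(C)C)CC(=C)[C@@]12C=CC(O[Si](C)(OCC)OCC)=CC2 | intermediate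
15 | (3S,6S)-3-(tert-butyldimethylsilyloxy)-1,1-dimethyl-5-methylidenespiro[5.5]undec-7-en-9-one | CC1(C)C[C@H](O[Si](C)(C)C(C)(C)C)CC(=C)[C@@]12C=CC(=O)CC2 | intermediate
16 | (3S,6S,9E)-9-(bromomethylidene)-3-(tert-butyldimethylsilyloxy)-1,1-dimethyl-5-methylidenespiro[5.5]undec-7-ene | CC1(C)C[C@H](O[Si](C)(C)C(C)(C)C)CC(=C)[C@@]12C=C/C(=C/Br)CC2 | intermediate
17 | (3S,6S,9E)-9-(bromomethylidene)-1,1-dimethyl-5-methylidenespiro[5.5]undec-7-en-3-ol | CC1(C)C[C@H](O)CC(=C)[C@@]12C=C/C(=C/Br)CC2 | intermediate
18 | (3S,5S,6S,9E)-9-(bromomethylidene)-1,1-dimethylspiro[5.5]undec-7-en-3-ol with a spiro-oxirane at C5, oxirane oxygen cis to the C3 hydroxyl | CC1(C)C[C@H](O)C[C@]3(OC3)[C@@]12C=C/C(=C/Br)CC2 | intermediate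
19 | (3S,5S,6S,9E)-9-(bromomethylidene)-1,1,5-trimethylspiro[5.5]undec-7-ene-3,5-diol | CC1(C)C[C@H](O)C[C@](C)(O)[C@@]12C=C/C(=C/Br)CC2 | intermediate
20 | (3R,5S,6S,9E)-3-bromo-9-(bromomethylidene)-1,1,5-trimethylspiro[5.5]undec-7-en-5-ol | CC1(C)C[C@@H](Br)C[C@](C)(O)[C@@]12C=C/C(=C/Br)CC2 | target

Total step count: 13. Longest linear sequence: 13 steps (anisole to 20).

Steps most likely to fail

Step 7. The six-membered ipso closure may be outrun by ortho hydroarylation to a seven-membered ring, by hydration of the gold-activated alkyne, or by acid-induced migration of the exocyclic double bond. The fallback keeps the C5–C6 disconnection but makes the bond by palladium. It sets out from aldehyde 7: asymmetric 2-bromoallylation with B-(2-bromoallyl)diisopinocampheylborane (antipode chosen to give the same spatial arrangement as in 10) should give (4S)-6-bromo-2-[4-(tert-butyldimethylsilyloxy)phenyl]-2-methylhept-6-en-4-ol F1. Silylation as in step 6 gives tert-butyl{4-[(4S)-6-bromo-4-(tert-butyldimethylsilyloxy)-2-methylhept-6-en-2-yl]phenoxy}dimethylsilane F2, and carbonate methanolysis gives 4-[(4S)-6-bromo-4-(tert-butyldimethylsilyloxy)-2-methylhept-6-en-2-yl]phenol F3. Dearomative ipso-alkenylation of the phenoxide (Pd(OAc)2, 2-dicyclohexylphosphino-2′,4′,6′-triisopropylbiphenyl, K2CO3, dioxane, 80 °C) then closes ring A: zerovalent palladium inserts into the alkenyl bromide, the phenoxide is palladated at the para carbon, and reductive elimination forms C5–C6. The route is rejoined at 13.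

Step 8. The catalyst may discriminate poorly between the two diastereotopic enone arms, or both arms may be reduced. The fallback sets out from 13 and first removes the problem of arm selection in the reduction: excess [(Ph3P)CuH]6 in wet benzene reduces both arms to (3S)-3-(tert-butyldimethylsilyloxy)-1,1-dimethyl-5-methylidenespiro[5.5]undecan-9-one F4, in which C6 is not stereogenic. Desymmetrising enolisation with C2-symmetric lithium bis(1-phenylethyl)amide (enantiomer as required for F5) in the presence of Me3SiCl at −100 °C in THF then selects one α-methylene group and gives (3S,6S)-3-(tert-butyldimethylsilyloxy)-1,1-dimethyl-5-methylidene-9-(trimethylsilyloxy)spiro[5.5]undec-8-ene F5. Saegusa–Ito oxidation with palladium diacetate in MeCN introduces the C7=C8 double bond and rejoins the route at 15.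

Step 9. The olefination may show poor geometric control, giving much Z isomer, and enolisation of the ketone by the basic ylide may compete. The fallback sets out from 15 and uses a boron-Wittig olefination (bis(pinacolato)borylmethane, lithium 2,2,6,6-tetramethylpiperidide, THF, −78 °C → rt). This reaction places boron trans to the bulkier carbonyl flank, the opposite sense to the halo-ylide, so it should favour the E isomer in exactly the case where the Wittig reaction favours Z. The product, separable from its isomer, is (3S,6S,9E)-3-(tert-butyldimethylsilyloxy)-1,1-dimethyl-5-methylidene-9-[(4,4,5,5-tetramethyl-1,3,2-dioxaborolan-2-yl)methylidene]spiro[5.5]undec-7-ene F6. Bromodeboronation with retention of geometry (CuBr2, THF/H2O, 60 °C) rejoins the route at 16.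

Further compounds
F1 | step 7 | (4S)-6-bromo-2-[4-(tert-butyldimethylsilyloxy)phenyl]-2-methylhept-6-en-4-ol | CC(C)(C[C@H](O)CC(Br)=C)c1ccc(O[Si](C)(C)C(C)(C)C)cc1
F2 | step 7 | tert-butyl{4-[(4S)-6-bromo-4-(tert-butyldimethylsilyloxy)-2-methylhept-6-en-2-yl]phenoxy}dimethylsilane | CC(C)(C[C@H](O[Si](C)(C)C(C)(C)C)CC(Br)=C)c1ccc(O[Si](C)(C)C(C)(C)C)cc1
F3 | step 7 | 4-[(4S)-6-bromo-4-(tert-butyldimethylsilyloxy)-2-methylhept-6-en-2-yl]phenol | CC(C)(C[C@H](O[Si](C)(C)C(C)(C)C)CC(Br)=C)c1ccc(O)cc1
F4 | step 8 | (3S)-3-(tert-butyldimethylsilyloxy)-1,1-dimethyl-5-methylidenespiro[5.5]undecan-9-one | CC1(C)C[C@H](O[Si](C)(C)C(C)(C)C)CC(=C)C12CCC(=O)CC2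
F5 | step 8 | (3S,6S)-3-(tert-butyldimethylsilyloxy)-1,1-dimethyl-5-methylidene-9-(trimethylsilyloxy)spiro[5.5]undec-8-ene | CC1(C)C[C@H](O[Si](C)(C)C(C)(C)C)CC(=C)[C@@]12CC=C(O[Si](C)(C)C)CC2
F6 | step 9 | (3S,6S,9E)-3-(tert-butyldimethylsilyloxy)-1,1-dimethyl-5-methylidene-9-[(4,4,5,5-tetramethyl-1,3,2-dioxaborolan-2-yl)methylidene]spiro[5.5]undec-7-ene | CC1(C)C[C@H](O[Si](C)(C)C(C)(C)C)CC(=C)[C@@]12C=C/C(=C/B3OC(C)(C)C(C)(C)O3)CC2
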